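**Plan**

- C2, C3 and C4 of the pyranone carry oxygen at C2 and C4 and link ring A to ring B. This 1,3-dioxygenated three-carbon unit is exactly what a 3,5-diarylisoxazole stores.
- Retrosynthesis: the 5-OH is traced to a 5-OMe; the O1–C2 bond is opened to the 1-(2-hydroxyaryl)-3-aryl-1,3-diketone; the diketone is masked as the isoxazole.
- The isoxazole is cut at C4–C3 and at C2–O (flavone numbering) into a ring-A nitrile oxide and a ring-B arylacetylene.
- Forward: the ring-A aldoxime comes from 3,4,5-trimethoxyphenol in three steps, the ring-B alkyne from 3,5-bis(benzyloxy)benzaldehyde in three steps. The isoxazole ring forms first; one hydrogenolysis then unmasks the enaminoketone and the phenols, acid closes the pyranone ring, and AlCl3 frees the 5-OH.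
- Stereochemistry: the target has no stereocentre; the oxime and enaminone geometries are transient and are lost.

Key step: step 7

Remark: the target is read as 5,3',5'-trihydroxy-6,7,2'-trimethoxyflavone, an achiral compound. Both starting materials are taken as commercial. The nitrile oxide is generated from the aldoxime with PhI(OAc)2 and not through a hydroximoyl chloride, because chlorinating agents would attack the free ring position of the electron-rich ring A.

**Route**

Step 1
Reactants: 1 3,4,5-trimethoxyphenol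
Product: 2 2-hydroxy-4,5,6-trimethoxybenzaldehyde
Conditions: MgCl2, Et3N, (CH2O)n, MeCN, reflux; then 1 M HCl
Reagents that add atoms: paraformaldehyde (as formaldehyde), C=O
Why: Magnesium-mediated ortho-formylation of a phenol (Casnati–Skattebøl reaction) delivers formaldehyde to the carbon next to the magnesium phenoxide, and because both ortho positions of 1 are equivalent only one aldehyde can form.

Step 2
Reactants: 2 2-hydroxy-4,5,6-trimethoxybenzaldehyde
Product: 3 2-(benzyloxy)-4,5,6-trimethoxybenzaldehyde
Conditions: BnBr, K2CO3, DMF, 60 °C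
Reagents that add atoms: benzyl bromide, BrCc1ccccc1
Why: Williamson ether synthesis on the phenoxide installs a benzyl group that should later leave in the same hydrogenolysis that opens the isoxazole.

Step 3
Reactants: 3 2-(benzyloxy)-4,5,6-trimethoxybenzaldehyde
Product: 4 (E)-2-(benzyloxy)-4,5,6-trimethoxybenzaldehyde oxime
Conditions: NH2OH·HCl, NaOAc, EtOH/H2O, 60 °C
Reagents that add atoms: hydroxylamine hydrochloride, NO.Cl
Why: Oxime formation by condensation of a non-enolisable aryl aldehyde with hydroxylamine tolerates the two ortho substituents and should give the E-oxime, whose geometry disappears in step 7.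

Step 4
Reactants: 5 3,5-bis(benzyloxy)benzaldehyde
Product: 6 3,5-bis(benzyloxy)-2-bromobenzaldehyde
Conditions: NBS (1 equiv), MeCN, 0 °C to rt
Reagents that add atoms: N-bromosuccinimide, O=C1CCC(=O)N1Br
Why: Electrophilic aromatic bromination should go to C2, which is para to one benzyloxy group and ortho to the other, while C4 between the two ether groups is shielded, as is established for 3,5-dialkoxybenzaldehydes.

Step 5
Reactants: 6 3,5-bis(benzyloxy)-2-bromobenzaldehyde
Product: 7 3,5-bis(benzyloxy)-2-methoxybenzaldehyde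
Conditions: NaOMe, CuBr (cat.), DMF/MeOH, 100 °C
Reagents that add atoms: sodium methoxide, [Na+].[O-]C
Why: Ullmann-type copper-catalysed methoxylation of an aryl bromide is assisted here by the ortho formyl group, and the benzyl ethers and the non-enolisable aldehyde should tolerate methoxide.

Step 6
Reactants: 7 3,5-bis(benzyloxy)-2-methoxybenzaldehyde
Product: 8 1,5-bis(benzyloxy)-3-ethynyl-2-methoxybenzene
Conditions: dimethyl (1-diazo-2-oxopropyl)phosphonate, K2CO3, MeOH/THF, rt
Reagents that add atoms: dimethyl (1-diazo-2-oxopropyl)phosphonate (Ohira–Bestmann reagent), COP(=O)(OC)C(=[N+]=[N-])C(C)=O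
Why: Seyferth–Gilbert homologation in the Ohira–Bestmann variant converts aryl aldehydes to terminal alkynes under mild carbonate conditions that leave the ethers untouched.

Step 7
Reactants: 4 (E)-2-(benzyloxy)-4,5,6-trimethoxybenzaldehyde oxime; 8 1,5-bis(benzyloxy)-3-ethynyl-2-methoxybenzene
Product: 10 3-[2-(benzyloxy)-4,5,6-trimethoxyphenyl]-5-[3,5-bis(benzyloxy)-2-methoxyphenyl]isoxazole, via nitrile oxide 9 (not isolated)
Conditions: PhI(OAc)2, TFA (cat.), MeOH/CH2Cl2, 0 °C to rt, then 50 °C
Reagents that add atoms: none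
Why: PhI(OAc)2 exchanges an acetate for the oxime and then loses iodobenzene and acetic acid, which dehydrogenates 4 to nitrile oxide 9 without any electrophilic halogen that could attack the free ring position of the electron-rich ring A. Dipole 9 then adds across the terminal alkyne of 8 in a concerted, thermally allowed [3+2] cycloaddition (Huisgen 1,3-dipolar cycloaddition of an aryl nitrile oxide to an arylacetylene is the closest known reaction type), forming the C–C bond from the nitrile oxide carbon to the terminal alkyne carbon and the C–O bond to the aryl-bearing carbon. The isoxazole ring thus closes in one intermolecular cycloaddition event in which both bonds are made together, not by a stepwise cyclisation, and no stereocentre is created. The selectivity needed is 3,5- over 3,4-regiochemistry, which a monosubstituted alkyne secures because the bulky dipole carbon bonds to the unhindered terminal carbon and the frontier-orbital coefficients favour the same orientation. The benzyloxy and methoxy groups flanking the nitrile oxide retard its dimerisation to the furoxan, so the slower cycloaddition of this hindered dipole can be completed by gentle warming. The ring then carries the 1,3-dicarbonyl oxidation level of C2–C4 unchanged to the hydrogenolysis of step 8.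

Step 8
Reactants: 10 3-[2-(benzyloxy)-4,5,6-trimethoxyphenyl]-5-[3,5-bis(benzyloxy)-2-methoxyphenyl]isoxazole
Product: 11 (Z)-3-amino-1-(3,5-dihydroxy-2-methoxyphenyl)-3-(2-hydroxy-4,5,6-trimethoxyphenyl)prop-2-en-1-one
Conditions: H2 (1 atm), 10% Pd/C, EtOAc/MeOH, rt
Reagents that add atoms: none
Why: Heterogeneous catalytic hydrogenolysis should cleave the weak N–O bond of the isoxazole to the hydrogen-bonded Z-enaminoketone and the three O-benzyl ethers in the same operation, while aryl methyl ethers and the vinylogous amide are inert at low pressure.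

Step 9
Reactants: 11 (Z)-3-amino-1-(3,5-dihydroxy-2-methoxyphenyl)-3-(2-hydroxy-4,5,6-trimethoxyphenyl)prop-2-en-1-one
Product: 13 2-(3,5-dihydroxy-2-methoxyphenyl)-5,6,7-trimethoxy-4H-chromen-4-one, via diketone 12 (not isolated)
Conditions: 2 M aq. HCl, AcOH, 90 °C
Reagents that add atoms: water, O
Why: Acid hydrolysis of the enaminone to the 1,3-diketone 12 followed by cyclodehydration (the closing stage of the Baker–Venkataraman flavone synthesis) can give only one chromone, because ring A alone carries a free ortho hydroxyl for the 6-exo-trig attack on the ring-B-side carbonyl.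

Step 10
Reactants: 13 2-(3,5-dihydroxy-2-methoxyphenyl)-5,6,7-trimethoxy-4H-chromen-4-one
Product: 14 2-(3,5-dihydroxy-2-methoxyphenyl)-5-hydroxy-6,7-dimethoxy-4H-chromen-4-one
Conditions: AlCl3 (excess), MeCN, rt to 50 °C; then H2O
Reagents that add atoms: none
Why: Chelation-controlled Lewis-acid demethylation, the standard selective 5-O-demethylation of polymethoxyflavones, should remove only the methyl group whose oxygen binds aluminium together with the 4-carbonyl in a six-membered chelate.

**Compound list**

1 | 3,4,5-trimethoxyphenol | COc1cc(O)cc(OC)c1OC | starting material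
2 | 2-hydroxy-4,5,6-trimethoxybenzaldehyde | COc1cc(O)c(C=O)c(OC)c1OC | intermediate
3 | 2-(benzyloxy)-4,5,6-trimethoxybenzaldehyde | COc1cc(OCc2ccccc2)c(C=O)c(OC)c1OC | intermediate
4 | (E)-2-(benzyloxy)-4,5,6-trimethoxybenzaldehyde oxime | COc1cc(OCc2ccccc2)c(/C=N/O)c(OC)c1OC | intermediate
5 | 3,5-bis(benzyloxy)benzaldehyde | O=Cc1cc(OCc2ccccc2)cc(OCc2ccccc2)c1 | starting material
6 | 3,5-bis(benzyloxy)-2-bromobenzaldehyde | O=Cc1cc(OCc2ccccc2)cc(OCc2ccccc2)c1Br | intermediate
7 | 3,5-bis(benzyloxy)-2-methoxybenzaldehyde | O=Cc1cc(OCc2ccccc2)cc(OCc2ccccc2)c1OC | intermediate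
8 | 1,5-bis(benzyloxy)-3-ethynyl-2-methoxybenzene | C#Cc1cc(OCc2ccccc2)cc(OCc2ccccc2)c1OC | intermediate
9 | 2-(benzyloxy)-4,5,6-trimethoxybenzonitrile oxide | COc1cc(OCc2ccccc2)c(C#[N+][O-])c(OC)c1OC | intermediate (formed in the flask, not isolated)
10 | 3-[2-(benzyloxy)-4,5,6-trimethoxyphenyl]-5-[3,5-bis(benzyloxy)-2-methoxyphenyl]isoxazole | COc1cc(OCc2ccccc2)c(-c2cc(-c3cc(OCc4ccccc4)cc(OCc4ccccc4)c3OC)on2)c(OC)c1OC | intermediate
11 | (Z)-3-amino-1-(3,5-dihydroxy-2-methoxyphenyl)-3-(2-hydroxy-4,5,6-trimethoxyphenyl)prop-2-en-1-one | COc1cc(O)c(/C(N)=C/C(=O)c2cc(O)cc(O)c2OC)c(OC)c1OC | intermediate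
12 | 1-(3,5-dihydroxy-2-methoxyphenyl)-3-(2-hydroxy-4,5,6-trimethoxyphenyl)propane-1,3-dione | COc1cc(O)c(C(=O)CC(=O)c2cc(O)cc(O)c2OC)c(OC)c1OC | intermediate (formed in the flask, not isolated)
13 | 2-(3,5-dihydroxy-2-methoxyphenyl)-5,6,7-trimethoxy-4H-chromen-4-one | COc1cc2oc(-c3cc(O)cc(O)c3OC)cc(=O)c2c(OC)c1OC | intermediate
14 | 2-(3,5-dihydroxy-2-methoxyphenyl)-5-hydroxy-6,7-dimethoxy-4H-chromen-4-one | COc1cc2oc(-c3cc(O)cc(O)c3OC)cc(=O)c2c(O)c1OC | target

**Step count and risks**

Total steps: 10. Longest linear sequence: 7 steps (steps 1–3 or 4–6, then 7–10).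

Steps most likely to fail:

1. Step 7. The cycloaddition of the doubly ortho-substituted dipole may be slow enough that oxidation of the electron-rich rings by the iodine reagent, or rearrangement of the nitrile oxide to the isocyanate, competes. The fallback sets out from aldehyde 3 and alkyne 8 and comes back to the route at flavone 13.
   - The lithium acetylide of 8 (n-BuLi, THF, −78 °C) should add to 3 to give racemic 1-[2-(benzyloxy)-4,5,6-trimethoxyphenyl]-3-[3,5-bis(benzyloxy)-2-methoxyphenyl]prop-2-yn-1-ol F1.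
   - MnO2 in CH2Cl2 should oxidise it to 1-[2-(benzyloxy)-4,5,6-trimethoxyphenyl]-3-[3,5-bis(benzyloxy)-2-methoxyphenyl]prop-2-yn-1-one F2.
   - Free hydroxylamine (NH2OH·HCl, K2CO3, EtOH, reflux) is expected to add in conjugate fashion to the unhindered alkyne carbon and close to 5-[2-(benzyloxy)-4,5,6-trimethoxyphenyl]-3-[3,5-bis(benzyloxy)-2-methoxyphenyl]isoxazole F3.
   - Hydrogenolysis as in step 8 should give (Z)-3-amino-3-(3,5-dihydroxy-2-methoxyphenyl)-1-(2-hydroxy-4,5,6-trimethoxyphenyl)prop-2-en-1-one F4.
   - The acid treatment of step 9 should hydrolyse F4 to the same diketone 12 and close it to 13.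

2. Step 5. Hydrodebromination, with methoxide acting as hydride donor, and methoxide attack on the formyl group may outpace C–O coupling at the doubly flanked bromide. The fallback sets out from bromide 6 and comes back at aldehyde 7.
   - Miyaura borylation (B2pin2, Pd(OAc)2, SPhos, KOAc, dioxane, 90 °C) should give 3,5-bis(benzyloxy)-2-(4,4,5,5-tetramethyl-1,3,2-dioxaborolan-2-yl)benzaldehyde F5.
   - Oxidation with one equivalent of NaBO3·4H2O in THF/H2O at rt should give 3,5-bis(benzyloxy)-2-hydroxybenzaldehyde F6.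
   - O-methylation (MeI, K2CO3, acetone) should then give 7.

3. Step 10. After the 5-O-aluminium chelate has formed, neighbouring-group delivery may strip the 6-methyl group or, from the 3'-phenoxide, the 2'-methyl group. The fallback sets out from 13 and comes back at target 14.
   - Acetylation (Ac2O, pyridine) should give 2-(3,5-diacetoxy-2-methoxyphenyl)-5,6,7-trimethoxy-4H-chromen-4-one F7, which has no free phenol next to a methoxy group.
   - BCl3 in CH2Cl2 at −78 to 0 °C should cleave only the chelated 5-methyl ether to 2-(3,5-diacetoxy-2-methoxyphenyl)-5-hydroxy-6,7-dimethoxy-4H-chromen-4-one F8.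
   - Methanolysis (K2CO3, MeOH, rt) should remove the acetates to give 14.

**Further compounds**

F1 | step 7 | 1-[2-(benzyloxy)-4,5,6-trimethoxyphenyl]-3-[3,5-bis(benzyloxy)-2-methoxyphenyl]prop-2-yn-1-ol (racemic) | COc1cc(OCc2ccccc2)c(C(O)C#Cc2cc(OCc3ccccc3)cc(OCc3ccccc3)c2OC)c(OC)c1OC
F2 | step 7 | 1-[2-(benzyloxy)-4,5,6-trimethoxyphenyl]-3-[3,5-bis(benzyloxy)-2-methoxyphenyl]prop-2-yn-1-one | COc1cc(OCc2ccccc2)c(C(=O)C#Cc2cc(OCc3ccccc3)cc(OCc3ccccc3)c2OC)c(OC)c1OC
F3 | step 7 | 5-[2-(benzyloxy)-4,5,6-trimethoxyphenyl]-3-[3,5-bis(benzyloxy)-2-methoxyphenyl]isoxazole | COc1cc(OCc2ccccc2)c(-c2cc(-c3cc(OCc4ccccc4)cc(OCc4ccccc4)c3OC)no2)c(OC)c1OC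
F4 | step 7 | (Z)-3-amino-3-(3,5-dihydroxy-2-methoxyphenyl)-1-(2-hydroxy-4,5,6-trimethoxyphenyl)prop-2-en-1-one | COc1cc(O)c(C(=O)/C=C(\N)c2cc(O)cc(O)c2OC)c(OC)c1OC
F5 | step 5 | 3,5-bis(benzyloxy)-2-(4,4,5,5-tetramethyl-1,3,2-dioxaborolan-2-yl)benzaldehyde | O=Cc1cc(OCc2ccccc2)cc(OCc2ccccc2)c1B1OC(C)(C)C(C)(C)O1
F6 | step 5 | 3,5-bis(benzyloxy)-2-hydroxybenzaldehyde | O=Cc1cc(OCc2ccccc2)cc(OCc2ccccc2)c1O
F7 | step 10 | 2-(3,5-diacetoxy-2-methoxyphenyl)-5,6,7-trimethoxy-4H-chromen-4-one | COc1cc2oc(-c3cc(OC(C)=O)cc(OC(C)=O)c3OC)cc(=O)c2c(OC)c1OC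
F8 | step 10 | 2-(3,5-diacetoxy-2-methoxyphenyl)-5-hydroxy-6,7-dimethoxy-4H-chromen-4-one | COc1cc2oc(-c3cc(OC(C)=O)cc(OC(C)=O)c3OC)cc(=O)c2c(O)c1OC
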